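A leftover started me. At 6.00 min the south-east run still held 79% of its starting material beside 23% of product, and the east run, at 6.00 min, held 80% beside 24%. The east run gave 0.300 for the product fraction divided by the leftover fraction, which I called the standing ratio. The south-east run gave 0.291, although east was charged 1.57 times as much. Where product and leftover together make up the charge, the product fraction is the ratio over one plus the ratio.

common to all: gas phase 19 mM (held); free catalyst 1.9 mM
- south-east: starting material 0.28 M; run made earlier
- east: starting material 0.44 M; run made earlier
- flask: starting material 0.20 M; time 8.0 min

| run | time / min | product / % | starting material / % |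
|---|---|---|---|
| south-east | 0.500 | 5 | 95 |
| south-east | 1.00 | 10 | 91 |
| south-east | 2.00 | 16 | 89 |
| south-east | 3.00 | 21 | 79 |
| south-east | 6.00 | 23 | 79 |
| east | 0.500 | 2 | 99 |
| east | 1.50 | 9 | 90 |
| east | 3.00 | 15 | 85 |
| east | 5.00 | 21 | 81 |
| east | 6.00 | 24 | 80 |

(scatter of a reading: 2 percentage points)

- at the start none of the gas phase is in solution

- the product standing at 8.0 min, as a percentage of the starting material charged
- the change that raises the amount of product at 8.0 min, in percent of the starting material charged most ("none" if none brings more than 2 percentage points) (birch / alder / oak / none)
- amount of product at 8.0 min, in percent of the starting material charged, after birch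

- birch: doubling the saturation concentration of gas phase, all else as stated
- alder: doubling the amount of free catalyst, all else as stated
- oak: doubling the transfer coefficient of the gas phase, all else as stated

Two extreme flasks could be done in the head. In the first, the new flask kept the pace read from the south-east run at 1.00 min, a pseudo-first-order loss of 0.105 min⁻¹, which gives 56.8% of product at 8.0 min. In the second, it already stood at the ratio, which gives 23.1%. I expected the new flask to lie between them, nearer the second: the south-east readings of product went from 21% at 3.00 min to 23% at 6.00 min, against a scatter of 2 percentage points.

I read the ratio as a balance that takes up dissolved gas (thermodynamic control). On that reading, birch doubles it, and my own reckoning gave 37.5%, below the forecast's figure, while alder and oak move the pace, not the ratio.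

The forecast gave 26%, chose birch and put that change at 43%, on different grounds: “This points to time-based catalyst death rather than product inhibition or a fixed turnover limit.”

The flask gave 26.8%. The best change was birch, at 42.8%, while alder added 0.13 points and oak 0.67 points.

    gas phase ⇌ dissolved gas, rate k1*(csat - [dissolved gas]) (kL = 0.0370 s⁻¹)
    starting material + dissolved gas + free catalyst ⇌ free catalyst + product (K = 20.0 L mol⁻¹, k = 590 L² mol⁻² s⁻¹)
    2 free catalyst → spent catalyst (k = 3.60 L mol⁻¹ s⁻¹)

The flask's standing ratio at 8.00 min was 0.365; doubled, it gives 42.2% of product, beside 42.8% after birch. Dissolved gas in this flask then stood at 98.4% of saturation. The neighbour flask, charged with 0.80 M of starting material, held 76.2% of saturation at 8.00 min. Scaling the ratio by these two shares gave 0.283 for the neighbour flask, and so 22.1% of product. The neighbour flask gave 20.5%, a standing ratio of 0.257.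

Readings and results are calculated for substances that don't exist; noise was put on by code.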